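## Analysis of the target

The target (34) is a germacranolide of the melampolide type. Its ten-membered carbocycle is numbered C1 (CH of the Z-alkene), C2, C3, C4 (bearing methyl C15), C5, C6 (lactone oxygen), C7 (bearing C11, with C12 the lactone carbonyl and C13 the exocyclic methylene), C8 (acyloxy), C9 (hydroxyl) and C10 (bearing methyl C14). C1=C10 is Z and C4=C5 is E, and an α-methylene-γ-butyrolactone is fused across C6–C7. The four ring stereocentres are contiguous (6S,7S,8S,9R); read literally from the descriptors, the lactone oxygen on C6, the C11 branch on C7, the ester oxygen on C8 and the hydroxyl on C9 all lie on one face. The fifth stereocentre (R) sits in the side chain, (R)-3-methyl-4-(octadecanoyloxy)butanoate, and is remote from the ring. Sensitive groups are the α-methylene lactone (Michael acceptor), the strained 1,5-diene (Cope shift on heating, transannular cyclisation in acid), the allylic lactone C–O bond, and the cis-8-acyloxy-9-hydroxy pair (acyl migration in base). The synthesis is hard because a medium ring must be made with one Z and one E trisubstituted alkene, next to an all-cis array of four stereocentres in which O8 and O9 must be told apart. The strategy rests on one feature: the 1,5-diene C10=C1–C2–C3–C4=C5 is the cycloreversion product of a bicyclo[2.2.0]hexane bonded C1–C4 and C5–C10. The remaining six-membered ring C5–C10, with C14 on C10, oxygen at C9 and the three-carbon branch on C7, is the skeleton of (S)-carvone (1).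

## Retrosynthetic reasoning

**C9–H.** The carbinol of 34 is taken back to the ketone 33. Keeping C9 as a ketone until the last step distinguishes O9 from O8 by oxidation level, so O8 can be acylated without a protecting group on O9. The forward step must add hydride 1,2 to the Z-enone from one face and leave the methylene lactone alone.

**O8 ester.** The ester C–O bond of 33 is cut to the hydroxy ketone 27 and the acid 32. The acid is a C5 unit, made from the half ester 28 and stearoyl chloride 30; the side chain is attached whole, late, because it adds nothing to the ring problem.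

**Lactone and methylene.** The C12–O6 bond and the C11=C13 double bond of 26 (the silyl ether of 27) are traced to the hydroxymethyl lactone 24 and from there to the triol 23, released from the silyl ether/acetonide 22. A 1,3-diol on C11 is chosen because oxidation of either arm gives the lactone and the other arm becomes the methylene by dehydration; no strong base is needed late.

**Ten-membered ring (key disconnection).** The ring of 22 is not cut in the usual sense. The bonds C1–C4 and C5–C10 are re-formed, which folds the two alkenes into the bicyclo[2.2.0]hexane of 21. This removes the macrocyclisation and both alkene-geometry problems at once. The forward reaction must break exactly these two bonds thermally and deliver Z at C1=C10 and E at C4=C5 without onward Cope shift.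

**Bicyclo[2.2.0]hexane.** 21 is cut at C10–C1 and C5–C4 to the enone 18 and 1-methylcyclobutene 20 (from methylenecyclobutane 19). This [2+2] photocycloaddition is the only way the strained core is reached directly; it must be head-to-tail, cis-fused and anti.

**O6.** The C6–O bond of 18 is taken back to the enone 13 through the trans alcohol 15 and its epimer 17. Oxidants attack C6 anti to the C7 branch, so the cis oxygen is reached by oxidation followed by inversion.

**O8.** The C8–O bond of 13 is taken back to the enone 8 through the trans ketol 10 and its epimer 12, by the same oxidation-then-inversion logic, done first while C6 is still unsubstituted.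

**C11 branch.** The dioxane of 8 is traced to the isopropenyl group of 1: one oxygen arrives by allylic chlorination and acetate displacement (2, 3), the other by hydroboration (4 to 6), followed by acetonide formation (7) and re-oxidation at C9 (8). Carvone supplies C5–C10, C14, the C9 oxygen, C11–C13 and the C7 configuration.

## Alternatives that were turned down

**Alternative 1:** The ring would be cut at C2–C3 with the six-membered ring C5–C10 restored. The substrate is the 1-vinyl-2-isopropenylcyclohexanol A1, with O6/O8 tied in a p-methoxybenzylidene acetal, O9 as a 2-naphthylmethyl ether and a two-carbon arm on C7. Forward, KN(SiMe3)2 with 18-crown-6 gives the C10 potassium alkoxide, an anionic oxy-Cope shift makes C2–C3 as C5–C10 breaks, and PhNTf2 traps the ring-expanded enolate as the enol triflate A2.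
- For: the shift runs at or below room temperature, so a thermal Cope return is not an issue; enolate formation pays for the ring strain; C9 already carries its oxygen with fixed configuration. On that last point it is stronger than the chosen route, which reduces a C9 ketone late.
- Against: C14 is missing and must be cross-coupled onto the E-enol triflate; C13 is missing, so the lactone needs a strong-base α-methylenation late; A1 needs vinyl addition to a crowded α,α′-dioxygenated cyclohexanone with control of a quaternary carbinol; the Z enolate geometry depends on one chair transition state being held by the bicyclic acetal.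
- Comparison: the chosen strategy takes all fifteen skeletal carbons, C14 and C15 included, from two cheap building blocks in two pericyclic steps. Alternative 1 is milder in its key step but needs many more steps to build A1 and to finish A2.

**Alternative 2:** The cis-diol would be cut at C8–C9, giving the open-chain lactone dialdehyde A3 (aldehyde on C7, Z-enal at C9). Forward, low-valent titanium from TiCl3(DME)1.5 and Zn–Cu (or SmI2) couples the two carbonyls to the ten-membered cis-8,9-diol lactone A4.
- For: one step makes the ring, the C8–C9 bond and both carbinol centres; metal-templated intramolecular pinacol coupling normally gives the cis-diol, which is the relationship needed; conditions are cold and neutral; the lactone is already in place. On mildness and on setting O8/O9 cis in one event it is as strong or stronger.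
- Against: A3 needs a linear synthesis with separate control of a Z and an E trisubstituted alkene and of C6/C7; a ten-membered ring must be closed against entropy at high dilution; the face of coupling relative to C7 is not secured; the enal ketyl is an allyl radical and can lose its Z geometry or couple at C1; over-reduction to the alkene is possible; the two free secondary hydroxyls of A4 must then be distinguished for acylation; C13 is missing.
- Comparison: the chosen strategy needs no macrocyclisation, gets both alkene geometries from ring-fusion stereochemistry, and distinguishes O8 from O9 by oxidation level.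

**Alternative 3:** The ring would be cut at C5–C6 and the methyl bond C4–C15, giving the ynal A5 (aldehyde C6 on C7; terminal alkyne C4≡C5 at the far end of the chain). Forward, zerovalent nickel Ni(cod)2 with the carbene IMes forms an oxanickelacycle from aldehyde and alkyne, Me2Zn transfers methyl to nickel, and reductive elimination gives the ten-membered E-allylic alcohol A6 with C15 installed.
- For: syn addition across the alkyne fixes the E alkene by mechanism, which is a firmer control than the chair selection the chosen route depends on; the step is catalytic and mild; C6–O and C15 come in one operation.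
- Against: endocyclic closure to a ten-membered ring holding an E alkene is at the lower limit of ring size for this chemistry and competes with exocyclic closure and dimerisation; the C6 configuration would come from macrocyclic 1,2-induction with no reliable model; Me2Zn can add directly to the aldehyde; A5 needs acyclic construction of the C7–C8–C9 triad and the Z-alkene; C13 is missing.
- Comparison: alternative 3 is stronger on the E-alkene and on mildness. The chosen strategy offers a far shorter route to its key-step substrate and ring formation with no ring-closing event.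

Key step: step 15

Remark on the chemistry: the stereodescriptors are read literally, which places O6, C11, O8 and O9 on one face of the ring (6S,7S,8S,9R).
Remark on the chemistry: the side-chain acid is a C5 unit, (R)-3-methyl-4-(octadecanoyloxy)butanoic acid; a 3-methylglutaric precursor would carry one carbon too many, so the acid is built from (R)-2-methylsuccinic acid 4-tert-butyl ester, taken as a catalogue compound.

## Steps

Step 1
Reactants: 1 (S)-carvone
Product: 2 (S)-5-(3-chloroprop-1-en-2-yl)-2-methylcyclohex-2-en-1-one
Conditions: Ca(OCl)2, CO2 (dry ice), CH2Cl2/H2O, 0 °C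
Reagents that add atoms: calcium hypochlorite, [Ca+2].[O-]Cl.[O-]Cl
Why: Ene-type allylic chlorination by HOCl made in the flask; only the electron-rich 1,1-disubstituted alkene reacts, the conjugated ring alkene is inert, and C7 is untouched.

Step 2
Reactants: 2 (S)-5-(3-chloroprop-1-en-2-yl)-2-methylcyclohex-2-en-1-one
Product: 3 (S)-2-(4-methyl-5-oxocyclohex-3-en-1-yl)allyl acetate
Conditions: KOAc, nBu4NI (cat.), DMF, 60 °C
Reagents that add atoms: potassium acetate, CC(=O)[O-].[K+]
Why: SN2 displacement of a primary allylic chloride by acetate with iodide catalysis; acetate is too weakly basic to enolise the enone.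

Step 3
Reactants: 3 (S)-2-(4-methyl-5-oxocyclohex-3-en-1-yl)allyl acetate
Product: 4 2-[(1S,5S)-5-hydroxy-4-methylcyclohex-3-en-1-yl]allyl acetate (C9 hydroxyl cis to the C7 branch)
Conditions: NaBH4, CeCl3·7H2O, MeOH, −78 → 0 °C
Reagents that add atoms: none
Why: Luche 1,2-reduction; axial hydride delivery to the half-chair with the C7 branch equatorial gives the cis carbinol, as for carvone itself. The carbinol is a placeholder that keeps the carbonyl away from the borane of step 4 and is re-oxidised in step 6.

Step 4
Reactants: 4 2-[(1S,5S)-5-hydroxy-4-methylcyclohex-3-en-1-yl]allyl acetate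
Product: 6 2-[(1S,5S)-5-hydroxy-4-methylcyclohex-3-en-1-yl]propane-1,3-diol, via alkylborane borinate 5 (not isolated)
Conditions: 9-BBN (2.5 equiv), THF, 0 °C → rt; then NaOH (3 M), H2O2 (30%), 0 → 45 °C
Reagents that add atoms: hydrogen peroxide, OO
Why: Brown hydroboration–oxidation; 9-BBN puts boron on the terminal carbon of the 1,1-disubstituted alkene and ignores the trisubstituted ring alkene, and the alkaline peroxide work-up also cleaves the acetate. C11 then carries two identical CH2OH arms and is not a stereocentre.

Step 5
Reactants: 6 2-[(1S,5S)-5-hydroxy-4-methylcyclohex-3-en-1-yl]propane-1,3-diol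
Product: 7 (1S,5S)-5-(2,2-dimethyl-1,3-dioxan-5-yl)-2-methylcyclohex-2-en-1-ol
Conditions: Me2C(OMe)2, PPTS (cat.), acetone, rt
Reagents that add atoms: 2,2-dimethoxypropane, COC(C)(C)OC
Why: Acetonide formation by transketalisation; the 1,3-diol closes the six-membered dioxane, and the secondary C9 hydroxyl cannot form a comparable ring and stays free.

Step 6
Reactants: 7 (1S,5S)-5-(2,2-dimethyl-1,3-dioxan-5-yl)-2-methylcyclohex-2-en-1-ol
Product: 8 (S)-5-(2,2-dimethyl-1,3-dioxan-5-yl)-2-methylcyclohex-2-en-1-one
Conditions: MnO2 (activated, excess), CH2Cl2, rt
Reagents that add atoms: none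
Why: MnO2 oxidation of an allylic alcohol restores the enone; the acetonide is stable under these neutral conditions.

Step 7
Reactants: 8 (S)-5-(2,2-dimethyl-1,3-dioxan-5-yl)-2-methylcyclohex-2-en-1-one
Product: 10 trans-8-hydroxy enone (C8 hydroxyl trans to the C7 dioxanyl group), via potassium dienolate 9 (not isolated)
Conditions: KN(SiMe3)2, THF, −78 °C; 3-phenyl-2-(phenylsulfonyl)oxaziridine, −78 °C; AcOH quench
Reagents that add atoms: 3-phenyl-2-(phenylsulfonyl)oxaziridine, O=S(=O)(N1OC1c1ccccc1)c1ccccc1
Why: Kinetic α′-enolisation and Davis hydroxylation; the electrophilic oxygen enters C8 anti to the C7 branch, as in α′-functionalisation of carvone. Any cis ketol formed is 12 itself, so both diastereomers converge after step 8.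

Step 8
Reactants: 10 trans-8-hydroxy enone
Product: 12 cis-8-hydroxy enone (C8 hydroxyl cis to the C7 dioxanyl group), via C8 formate 11 (not isolated)
Conditions: PPh3, DIAD, HCO2H, THF, 0 °C → rt; then KHCO3, MeOH, 0 °C
Reagents that add atoms: formic acid, O=CO
Why: Mitsunobu inversion; formate displaces the oxyphosphonium group at the carbonyl-activated C8 by SN2 while C6 is still unsubstituted, and the formate is cleaved by bicarbonate methanolysis mild enough not to epimerise the ketol. Inversion sets O8 cis to the C7 branch.

Step 9
Reactants: 12 cis-8-hydroxy enone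
Product: 13 cis-8-(tert-butyldimethylsilyloxy) enone
Conditions: TBSCl, imidazole, DMAP (cat.), DMF, rt
Reagents that add atoms: tert-butyldimethylsilyl chloride, C[Si](C)(Cl)C(C)(C)C
Why: Silylation under non-enolising conditions (a silyl triflate with base could enolise the ketone and scramble C8).

Step 10
Reactants: 13 cis-8-(tert-butyldimethylsilyloxy) enone
Product: 15 trans-6-hydroxy enone (C6 hydroxyl trans to the C7 and C8 substituents), via silyl dienol ether 14 (not isolated)
Conditions: TMSOTf, Et3N, CH2Cl2, 0 °C; then DMDO, acetone/CH2Cl2, −78 → −20 °C; aqueous NaHCO3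
Reagents that add atoms: dimethyldioxirane, CC1(C)OO1
Why: Vinylogous Rubottom oxidation; soft enolisation removes a γ-proton at C6 (the α′-proton is shielded by the silyl ether and the C7 branch), and DMDO epoxidises the terminal C5=C6 bond of the linear silyl dienol ether, which collapses to the γ-hydroxy enone. Attack comes from the face opposite the C7 branch and the C8 silyl ether; any cis alcohol formed is 17 itself.

Step 11
Reactants: 15 trans-6-hydroxy enone
Product: 17 cis-6-hydroxy enone (O6, the C7 branch and O8 all cis), via C6 formate 16 (not isolated)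
Conditions: PPh3, DIAD, HCO2H, THF/toluene, 0 °C → rt; then KHCO3, MeOH, 0 °C
Reagents that add atoms: formic acid, O=CO
Why: Mitsunobu inversion at the allylic C6; in the conformer with the leaving group axial there is no antiperiplanar β-hydrogen (the C7 branch is anti), which suppresses elimination, and the small formate enters gauche to that branch. Inversion completes the all-cis O6/C7/O8 array.

Step 12
Reactants: 17 cis-6-hydroxy enone
Product: 18 all-cis enone with 6-O-triethylsilyl and 8-O-tert-butyldimethylsilyl groups (photosubstrate)
Conditions: TESCl, imidazole, DMF, 0 °C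
Reagents that add atoms: triethylsilyl chloride, CC[Si](Cl)(CC)CC
Why: Silylation of the allylic alcohol; a TES group is chosen so that it falls with the acetonide in step 16 while the TBS ether stays.

Step 13
Reactants: 19 methylenecyclobutane
Product: 20 1-methylcyclobutene
Conditions: KOtBu (0.2 equiv), DMSO, 70 °C; product distilled out (bp 37 °C) and fractionated
Reagents that add atoms: none
Why: Base-catalysed prototropic isomerisation of the exocyclic alkene to the more substituted endocyclic isomer, which is the lower-boiling component and is removed as it forms.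

Step 14
Reactants: 18 all-cis silylated enone; 20 1-methylcyclobutene
Product: 21 cis,anti,cis tricyclic photoadduct (bicyclo[2.2.0]hexane bonded C1–C4 and C5–C10, on the face opposite O6, C11 and O8)
Conditions: 20 (10 equiv), hν (λ ≥ 350 nm, uranium-glass filter), CH2Cl2, −40 °C
Reagents that add atoms: none
Why: Triplet enone–alkene [2+2] photocycloaddition through a 1,4-biradical. Head-to-tail regiochemistry is expected: the more substituted alkene carbon C4 bonds to the β-carbon C5 and the CH carbon C1 to the methyl-bearing C10, which also avoids joining two fully substituted carbons. The alkene approaches the face opposite the three cis substituents, the six/four fusion closes cis, and the outer ring lies anti. The choice of π-face does not affect the outcome, because C1, C4, C5 and C10 all become trigonal in step 15.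

Step 15
Reactants: 21 cis,anti,cis tricyclic photoadduct
Product: 22 ten-membered (1(10)Z,4E)-dienone with C9 ketone, 6-O-triethylsilyl, 8-O-tert-butyldimethylsilyl and C7 dioxanyl groups
Conditions: flash vacuum thermolysis: sublimed (≤150 °C, 10^-4 mbar) through a base-washed quartz tube at 500 °C, contact ca. 10 ms, condensed at −196 °C
Reagents that add atoms: none
Why: Heat breaks the strained central C1–C4 bond of the bicyclo[2.2.0]hexane to a cyclohexane-1,4-diyl (tertiary at C4), which relaxes from boat to chair and then cleaves C5–C10, the bond aligned with both radical orbitals; the net change is a stepwise retro-[2+2]. The closest known reaction type is the thermal cycloreversion of cyclohexenone–cyclobutene photoadducts to cis,trans-cyclodeca-1,5-dienes, including adducts of 1-methylcyclobutene. The ten-membered ring is not closed by bond formation; it is released by ring expansion when the two bonds shared by the six- and four-membered rings are lost. No stereocentre is formed: C1, C4, C5 and C10 become trigonal and C6, C7 and C8 are not involved. The step needs C5–C10 rather than C2–C3 to break; C5–C10 cleavage gives the conjugated enone and two trisubstituted alkenes, whereas C2–C3 cleavage would give a divinylcyclohexanone. It needs Z at C1=C10 and E at C4=C5; the cis,anti,cis fusion lets the boat diyl flip to the chair with C14 equatorial, which puts C9 axial on C10 (cis to C2, hence Z) and C6 equatorial on C5 (trans to C3, hence E), while the other chair would carry both C14 and C6 axial. It needs no onward Cope shift; that shift would have to bond C5 to the fully substituted C10 and give up enone conjugation, and millisecond contact at high temperature favours the high-entropy fragmentation over the ordered Cope transition state.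

Step 16
Reactants: 22 ten-membered Z,E-dienone
Product: 23 dienone triol (free C6 hydroxyl and two CH2OH arms on C11; 8-O-TBS retained)
Conditions: AcOH/THF/H2O (3:1:1), 35 °C
Reagents that add atoms: none
Why: Acid hydrolysis removes the TES ether and the acetonide together; the secondary TBS ether next to the ketone survives, and the aqueous medium avoids mixed methyl ketals between O6 and C9.

Step 17
Reactants: 23 dienone triol
Product: 24 cis-fused hydroxymethyl γ-lactone (C12 carbonyl, C13 as CH2OH; C11 epimers, both usable)
Conditions: TEMPO (0.2 equiv), PhI(OAc)2 (2.5 equiv), CH2Cl2, rt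
Reagents that add atoms: none
Why: TEMPO/PhI(OAc)2 oxidative lactonisation; a primary alcohol is oxidised to the aldehyde, which closes a five-membered lactol onto the cis C6 hydroxyl and is oxidised on to the lactone. The hindered secondary allylic C6 hydroxyl reacts more slowly and is consumed as the lactol; either arm may react because both C11 epimers converge in step 18.

Step 18
Reactants: 24 hydroxymethyl lactone
Product: 26 α-methylene lactone with 8-O-TBS and C9 ketone, via C13 mesylate 25 (not isolated)
Conditions: MsCl, Et3N, CH2Cl2, 0 °C; then DBU, 0 °C → rt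
Reagents that add atoms: none
Why: Mesylation of the only free hydroxyl followed by E1cB elimination through the lactone enolate gives the exocyclic methylene.

Step 19
Reactants: 26 α-methylene lactone 8-O-TBS ketone
Product: 27 α-methylene lactone 8-hydroxy ketone
Conditions: HF·pyridine, pyridine, THF, 0 °C → rt
Reagents that add atoms: none
Why: Buffered fluoride desilylation; it is non-basic, so neither the ketol stereocentre nor the methylene lactone is endangered.

Step 20
Reactants: 28 (R)-4-(tert-butoxy)-2-methyl-4-oxobutanoic acid
Product: 29 tert-butyl (R)-4-hydroxy-3-methylbutanoate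
Conditions: BH3·SMe2, THF, 0 °C → rt; MeOH quench
Reagents that add atoms: none
Why: Borane reduces the carboxylic acid chemoselectively in the presence of the tert-butyl ester; the stereocentre is not touched and keeps its R descriptor.

Step 21
Reactants: 29 tert-butyl (R)-4-hydroxy-3-methylbutanoate; 30 octadecanoyl chloride
Product: 31 tert-butyl (R)-3-methyl-4-(octadecanoyloxy)butanoate
Conditions: pyridine, DMAP (cat.), CH2Cl2, 0 °C → rt
Reagents that add atoms: none
Why: Acylation of a primary alcohol with an acid chloride; prompt acylation also forestalls lactonisation of the hydroxy ester.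

Step 22
Reactants: 31 tert-butyl (R)-3-methyl-4-(octadecanoyloxy)butanoate
Product: 32 (R)-3-methyl-4-(octadecanoyloxy)butanoic acid
Conditions: TFA, CH2Cl2, 0 °C → rt
Reagents that add atoms: none
Why: Acidolysis of the tert-butyl ester with loss of isobutene; the primary alkyl ester is stable to anhydrous acid.

Step 23
Reactants: 27 α-methylene lactone 8-hydroxy ketone; 32 (R)-3-methyl-4-(octadecanoyloxy)butanoic acid
Product: 33 8-O-acyl ketone (full side chain on O8, C9 ketone, α-methylene lactone)
Conditions: EDC·HCl, DMAP (0.2 equiv), CH2Cl2, 0 °C → rt
Reagents that add atoms: none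
Why: Steglich esterification of the secondary ketol; with C9 still a ketone there is no second hydroxyl to compete, and the C8 configuration is retained because the C8–O bond is not broken.

Step 24
Reactants: 33 8-O-acyl ketone
Product: 34 target, (6S,7S,8S,9R)-8-[(R)-3-methyl-4-(octadecanoyloxy)butanoyloxy]-9-hydroxy-germacra-1(10)Z,4E,11(13)-trien-12,6-olide
Conditions: NaBH4, CeCl3·7H2O, MeOH/THF, −78 °C; AcOH quench at −78 °C
Reagents that add atoms: none
Why: Luche 1,2-reduction of the Z-enone; at −78 °C the ketone should react far faster than the methylene lactone or the esters, and a cold acidic quench limits acyl migration. The new C9 centre should arise by hydride delivery from the ring periphery anti to the C8 acyloxy group, giving the 8,9-cis carbinol when the C7–C8–C9–C10 segment is gauche; this is the least secure stereochemical prediction of the route.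

## Compound list

1 | (S)-carvone | CC(=C)[C@H]1CC=C(C)C(=O)C1 | starting material
2 | (S)-5-(3-chloroprop-1-en-2-yl)-2-methylcyclohex-2-en-1-one | O=C1C(C)=CC[C@H](C(=C)CCl)C1 | intermediate
3 | (S)-2-(4-methyl-5-oxocyclohex-3-en-1-yl)allyl acetate | O=C1C(C)=CC[C@H](C(=C)COC(C)=O)C1 | intermediate
4 | 2-[(1S,5S)-5-hydroxy-4-methylcyclohex-3-en-1-yl]allyl acetate | O[C@@H]1C(C)=CC[C@H](C(=C)COC(C)=O)C1 | intermediate
5 | alkylborane borinate (9-BBN on C13 and on O9; C11 epimers) | CC(=O)OCC(CB1C2CCCC1CCC2)[C@H]1CC=C(C)[C@@H](OB2C3CCCC2CCC3)C1 | intermediate (not isolated)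
6 | 2-[(1S,5S)-5-hydroxy-4-methylcyclohex-3-en-1-yl]propane-1,3-diol | O[C@@H]1C(C)=CC[C@H](C(CO)CO)C1 | intermediate
7 | (1S,5S)-5-(2,2-dimethyl-1,3-dioxan-5-yl)-2-methylcyclohex-2-en-1-ol | O[C@@H]1C(C)=CC[C@H](C2COC(C)(C)OC2)C1 | intermediate
8 | (S)-5-(2,2-dimethyl-1,3-dioxan-5-yl)-2-methylcyclohex-2-en-1-one | O=C1C(C)=CC[C@H](C2COC(C)(C)OC2)C1 | intermediate
9 | potassium cross-conjugated dienolate of 8 (C8=C9) | [K+].[O-]C1=C[C@@H](C2COC(C)(C)OC2)CC=C1C | intermediate (not isolated)
10 | trans-8-hydroxy enone (O8 trans to the C7 dioxanyl group) | O=C1C(C)=CC[C@H](C2COC(C)(C)OC2)[C@H]1O | intermediate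
11 | cis-8-formyloxy enone | O=C1C(C)=CC[C@H](C2COC(C)(C)OC2)[C@@H]1OC=O | intermediate (not isolated)
12 | cis-8-hydroxy enone (O8 cis to the C7 dioxanyl group) | O=C1C(C)=CC[C@H](C2COC(C)(C)OC2)[C@@H]1O | intermediate
13 | cis-8-(tert-butyldimethylsilyloxy) enone | O=C1C(C)=CC[C@H](C2COC(C)(C)OC2)[C@@H]1O[Si](C)(C)C(C)(C)C | intermediate
14 | linear trimethylsilyl dienol ether of 13 (C9=C10, C5=C6) | C[Si](C)(C)OC1=C(C)C=C[C@H](C2COC(C)(C)OC2)[C@@H]1O[Si](C)(C)C(C)(C)C | intermediate (not isolated)
15 | trans-6-hydroxy-cis-8-silyloxy enone (O6 trans to C7 and C8 substituents) | O=C1C(C)=C[C@@H](O)[C@H](C2COC(C)(C)OC2)[C@@H]1O[Si](C)(C)C(C)(C)C | intermediate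
16 | all-cis 6-formyloxy-8-silyloxy enone | O=C1C(C)=C[C@H](OC=O)[C@H](C2COC(C)(C)OC2)[C@@H]1O[Si](C)(C)C(C)(C)C | intermediate (not isolated)
17 | all-cis 6-hydroxy-8-silyloxy enone | O=C1C(C)=C[C@H](O)[C@H](C2COC(C)(C)OC2)[C@@H]1O[Si](C)(C)C(C)(C)C | intermediate
18 | all-cis enone, 6-O-TES, 8-O-TBS, C7 2,2-dimethyl-1,3-dioxan-5-yl | O=C1C(C)=C[C@H](O[Si](CC)(CC)CC)[C@H](C2COC(C)(C)OC2)[C@@H]1O[Si](C)(C)C(C)(C)C | intermediate
19 | methylenecyclobutane | C=C1CCC1 | starting material
20 | 1-methylcyclobutene | CC1=CCC1 | intermediate
21 | cis,anti,cis tricyclic photoadduct (6-O-TES, 8-O-TBS, C7 dioxanyl) | O=C1[C@@]2(C)[C@@H]3CC[C@]3(C)[C@H]2[C@H](O[Si](CC)(CC)CC)[C@H](C4COC(C)(C)OC4)[C@@H]1O[Si](C)(C)C(C)(C)C | intermediate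
22 | ten-membered (1(10)Z,4E)-dienone, C9 ketone (6-O-TES, 8-O-TBS, C7 dioxanyl) | O=C1/C(C)=C\CC/C(C)=C/[C@H](O[Si](CC)(CC)CC)[C@H](C2COC(C)(C)OC2)[C@@H]1O[Si](C)(C)C(C)(C)C | intermediate
23 | dienone triol (6-OH, C11 bis-hydroxymethyl, 8-O-TBS) | O=C1/C(C)=C\CC/C(C)=C/[C@H](O)[C@H](C(CO)CO)[C@@H]1O[Si](C)(C)C(C)(C)C | intermediate
24 | cis-fused 13-hydroxy-12,6-lactone, 8-O-TBS, C9 ketone (C11 epimers) | O=C1/C(C)=C\CC/C(C)=C/[C@@H]2OC(=O)C(CO)[C@@H]2[C@@H]1O[Si](C)(C)C(C)(C)C | intermediate
25 | C13 mesylate of 24 | O=C1/C(C)=C\CC/C(C)=C/[C@@H]2OC(=O)C(COS(C)(=O)=O)[C@@H]2[C@@H]1O[Si](C)(C)C(C)(C)C | intermediate (not isolated)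
26 | α-methylene lactone, 8-O-TBS, C9 ketone | O=C1/C(C)=C\CC/C(C)=C/[C@@H]2OC(=O)C(=C)[C@@H]2[C@@H]1O[Si](C)(C)C(C)(C)C | intermediate
27 | α-methylene lactone, 8-hydroxy, C9 ketone | O=C1/C(C)=C\CC/C(C)=C/[C@@H]2OC(=O)C(=C)[C@@H]2[C@@H]1O | intermediate
28 | (R)-4-(tert-butoxy)-2-methyl-4-oxobutanoic acid | CC(C)(C)OC(=O)C[C@@H](C)C(=O)O | starting material
29 | tert-butyl (R)-4-hydroxy-3-methylbutanoate | CC(C)(C)OC(=O)C[C@@H](C)CO | intermediate
30 | octadecanoyl chloride | CCCCCCCCCCCCCCCCCC(Cl)=O | starting material
31 | tert-butyl (R)-3-methyl-4-(octadecanoyloxy)butanoate | CC(C)(C)OC(=O)C[C@@H](C)COC(=O)CCCCCCCCCCCCCCCCC | intermediate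
32 | (R)-3-methyl-4-(octadecanoyloxy)butanoic acid | OC(=O)C[C@@H](C)COC(=O)CCCCCCCCCCCCCCCCC | intermediate
33 | 8-O-acyl ketone (full side chain, α-methylene lactone, C9 ketone) | O=C1/C(C)=C\CC/C(C)=C/[C@@H]2OC(=O)C(=C)[C@@H]2[C@@H]1OC(=O)C[C@@H](C)COC(=O)CCCCCCCCCCCCCCCCC | intermediate
34 | CNP0114940.1 | C=C1C(=O)O[C@H]2/C=C(\C)CC/C=C(/C)[C@@H](O)[C@@H](OC(=O)C[C@@H](C)COC(=O)CCCCCCCCCCCCCCCCC)[C@@H]12 | target

## Step count and least certain steps

Total: 24 steps. Longest linear sequence: 20 steps (steps 1–12, 14–19, 23 and 24); steps 13 and 20–22 are side branches.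

**Step 15 (key step).** The most likely failure is that the Z,E-dienone, once formed, goes on by Cope shift to the cis-divinylcyclohexanone before it leaves the hot zone. A second risk is that the heavy doubly silylated substrate sublimes too slowly and loses silyl or acetal groups on the hot surface. Fallback: the cycloreversion is moved to a lighter and stiffer substrate. It sets out from 21. Aqueous acetic acid gives the tricyclic triol F1; TEMPO/PhI(OAc)2 gives the tricyclic hydroxymethyl lactone F2; MsCl/Et3N gives the tricyclic mesylate F3; DBU gives the tricyclic α-methylene lactone F4. Flash thermolysis of F4 then gives 26 directly, where the route is rejoined. F4 carries no acid-labile group, is far more volatile, and its cis-fused lactone across C6–C7 stiffens the ring segment next to C5, which should raise the barrier of the chair-like Cope transition state.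

**Step 14.** The likely failure is poor regio- or ring-fusion selectivity, or slow addition with competing enone decay, because the α-methyl enone carries a bulky silyl ether next to the reacting β-carbon and the alkene is trisubstituted. Fallback: the lactone is built before the photocycloaddition. It sets out from 17. Aqueous acetic acid gives the enone triol F5 and TEMPO/PhI(OAc)2 gives the bicyclic hydroxymethyl lactone enone F6, a rigid cis-fused enone with one open convex face and no silyl ether beside C5. Irradiation of F6 with 20 should give the tricyclic hydroxymethyl lactone F2, which goes on through the tricyclic mesylate F3 and the tricyclic α-methylene lactone F4 to 26 as described for step 15.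

**Step 8.** The likely failure is elimination or incomplete inversion, because SN2 at the ketol carbon must bring the nucleophile in next to the branched C7. Fallback: the cis isomer is made by kinetic protonation instead of substitution. It sets out from 10. TBSCl/imidazole gives the trans-8-silyloxy enone F7; LDA at −78 °C gives its lithium enolate F8; protonation at −78 °C with 2,6-di-tert-butyl-4-methylphenol (then aqueous NH4Cl) delivers the proton to C8 from the face opposite the C7 branch and gives 13, where the route is rejoined.

**Step 11.** The likely failure is slow substitution with SN2′ attack or elimination taking over, because the nucleophile has to enter C6 on the face that carries the C7 branch and the C8 silyl ether. Fallback: the cis alcohol is made by reduction instead of substitution. It sets out from 15. Dess–Martin periodinane gives the ene-dione F9, and NaBH4/CeCl3·7H2O at −78 °C should deliver hydride to C6 from the open face anti to both substituents and give 17, where the route is rejoined. Weak points of this fallback are the choice between the C6 and C9 carbonyls and possible epimerisation at C7 in F9.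

**Step 24.** The likely failures are hydride delivery to the wrong face of C9, some conjugate reduction of the methylene lactone, and acyl migration from O8 to O9 in the alkoxide. Fallback: C9 is reduced before the side chain is attached and O9 is protected. It sets out from 26. NaBH4/CeCl3·7H2O gives the C9 alcohol F10; wrong-face material is returned to 26 by MnO2, which is clean at this stage because O8 carries a silyl ether that can neither migrate nor participate. Allyl chloroformate/pyridine gives the 9-O-allyloxycarbonyl compound F11; HF·pyridine gives the 8-hydroxy carbonate F12; EDC/DMAP with 32 gives the fully acylated carbonate F13; zerovalent palladium Pd(PPh3)4 with dimedone removes the carbonate and gives 34.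

## Further compounds

F1 | step 15 | tricyclic triol (6-OH, C11 bis-hydroxymethyl, 8-O-TBS) | O=C1[C@@]2(C)[C@@H]3CC[C@]3(C)[C@H]2[C@H](O)[C@H](C(CO)CO)[C@@H]1O[Si](C)(C)C(C)(C)C
F2 | step 15 | tricyclic hydroxymethyl lactone (C11 epimers) | O=C1[C@@]2(C)[C@@H]3CC[C@]3(C)[C@H]2[C@@H]4OC(=O)C(CO)[C@@H]4[C@@H]1O[Si](C)(C)C(C)(C)C
F3 | step 15 | tricyclic C13 mesylate | O=C1[C@@]2(C)[C@@H]3CC[C@]3(C)[C@H]2[C@@H]4OC(=O)C(COS(C)(=O)=O)[C@@H]4[C@@H]1O[Si](C)(C)C(C)(C)C
F4 | step 15 | tricyclic α-methylene lactone | O=C1[C@@]2(C)[C@@H]3CC[C@]3(C)[C@H]2[C@@H]4OC(=O)C(=C)[C@@H]4[C@@H]1O[Si](C)(C)C(C)(C)C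
F5 | step 14 | enone triol (6-OH, C11 bis-hydroxymethyl, 8-O-TBS) | O=C1C(C)=C[C@H](O)[C@H](C(CO)CO)[C@@H]1O[Si](C)(C)C(C)(C)C
F6 | step 14 | bicyclic hydroxymethyl lactone enone (C11 epimers) | O=C1C(C)=C[C@@H]2OC(=O)C(CO)[C@@H]2[C@@H]1O[Si](C)(C)C(C)(C)C
F7 | step 8 | trans-8-(tert-butyldimethylsilyloxy) enone | O=C1C(C)=CC[C@H](C2COC(C)(C)OC2)[C@H]1O[Si](C)(C)C(C)(C)C
F8 | step 8 | lithium enolate of F7 (C8=C9) | [Li+].[O-]C1=C(O[Si](C)(C)C(C)(C)C)[C@@H](C2COC(C)(C)OC2)CC=C1C
F9 | step 11 | ene-dione (C6 and C9 ketones, 8-O-TBS) | O=C1C(C)=CC(=O)[C@H](C2COC(C)(C)OC2)[C@@H]1O[Si](C)(C)C(C)(C)C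
F10 | step 24 | 9-hydroxy α-methylene lactone, 8-O-TBS | O[C@@H]1/C(C)=C\CC/C(C)=C/[C@@H]2OC(=O)C(=C)[C@@H]2[C@@H]1O[Si](C)(C)C(C)(C)C
F11 | step 24 | 9-O-allyloxycarbonyl, 8-O-TBS | C=CCOC(=O)O[C@@H]1/C(C)=C\CC/C(C)=C/[C@@H]2OC(=O)C(=C)[C@@H]2[C@@H]1O[Si](C)(C)C(C)(C)C
F12 | step 24 | 9-O-allyloxycarbonyl, 8-hydroxy | C=CCOC(=O)O[C@@H]1/C(C)=C\CC/C(C)=C/[C@@H]2OC(=O)C(=C)[C@@H]2[C@@H]1O
F13 | step 24 | 9-O-allyloxycarbonyl, 8-O-acyl (full side chain) | C=CCOC(=O)O[C@@H]1/C(C)=C\CC/C(C)=C/[C@@H]2OC(=O)C(=C)[C@@H]2[C@@H]1OC(=O)C[C@@H](C)COC(=O)CCCCCCCCCCCCCCCCC
A1 | alternative 1 | 1-vinyl-2-isopropenylcyclohexanol with 6,8-O-p-methoxybenzylidene acetal, 9-O-(2-naphthylmethyl) and C7 2-(triethylsilyloxy)ethyl (both alkenyl groups drawn on the face opposite the oxygens) | O[C@]1(C=C)[C@@H](C(C)=C)[C@@H]2O[C@@H](c3ccc(OC)cc3)O[C@H]([C@@H]1OCc4ccc5ccccc5c4)[C@H]2CCO[Si](CC)(CC)CC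
A2 | alternative 1 | ten-membered 1(10),4-dienyl C10 triflate | O=S(=O)(O/C1=C/CC/C(C)=C/[C@@H]2O[C@@H](c3ccc(OC)cc3)O[C@H]([C@@H]1OCc4ccc5ccccc5c4)[C@H]2CCO[Si](CC)(CC)CC)C(F)(F)F
A3 | alternative 2 | open-chain lactone dialdehyde (C8 aldehyde, C9 Z-enal) | O=C/C(C)=C\CC/C(C)=C/[C@@H]1OC(=O)C[C@@H]1C=O
A4 | alternative 2 | ten-membered cis-8,9-diol lactone | O[C@@H]1/C(C)=C\CC/C(C)=C/[C@@H]2OC(=O)C[C@@H]2[C@@H]1O
A5 | alternative 3 | open-chain ynal (C6 aldehyde, terminal alkyne C4≡C5, C12 methyl ester) | O=C[C@H](CC(=O)OC)[C@H](OCc1ccc(OC)cc1)[C@H](O[Si](C)(C)C(C)(C)C)/C(C)=C\CCC#C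
A6 | alternative 3 | ten-membered E-allylic C6 alcohol with C12 methyl ester | O[C@H]1/C=C(\C)CC/C=C(/C)[C@@H](O[Si](C)(C)C(C)(C)C)[C@@H](OCc2ccc(OC)cc2)[C@H]1CC(=O)OC
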